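**Strategy.** The route rests on cutting the bond between ring C2 and the first carbon of the butanoate chain, the bromotrienyne arm being traced back to a hydroxymethyl group on C5. The key step exploits the trans relationship of C2 and C5 across the oxolane ring (O1, C2, C3, C4, C5). An Ireland–Claisen rearrangement of a thymidine-derived furanoid glycal acetate forms the C2–CH2 bond and sets C2 in one operation by relaying chirality from the sugar C3–O bond, while sugar C4 becomes C5 untouched. The precursor is a 2,3-dihydrofuran carrying the acetate on C3 and a silyloxymethyl group on C4, trans to each other. Two-carbon extension, hydrogenation, alkyne formation and a Sonogashira coupling follow.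

Key step: step 3

Remark: the oxolane atoms are numbered O1, C2 (butanoate side) to C5 (alkynyl side); Wittig product 13 is drawn as its (E)-isomer, but either geometry serves because that alkene is hydrogenated in step 6.

Step 1
Reactants: 1 thymidine
Product: 2 5'-O-(tert-butyldimethylsilyl)thymidine
Conditions: TBSCl (1.1 equiv), imidazole, DMF, 0 °C → rt
Reagents that add atoms: tert-butyldimethylsilyl chloride, CC(C)(C)[Si](C)(C)Cl
Why: Silyl ether formation with a bulky chlorosilane should select the primary 5'-hydroxyl over the secondary 3'-hydroxyl, and no stereocentre is touched.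

Step 2
Reactants: 2 5'-O-(tert-butyldimethylsilyl)thymidine
Product: 4 (2R,3S)-2-(tert-butyldimethylsilyloxymethyl)-2,3-dihydrofuran-3-ol, via glycal trimethylsilyl ether 3 (not isolated)
Conditions: (Me3Si)2NH, (NH4)2SO4 (cat.), reflux; evaporate; K2CO3 (cat.), MeOH, 0 °C → rt
Reagents that add atoms: none
Why: Glycal formation from a 2'-deoxynucleoside: silylation of thymine turns it into a leaving group, elimination across C1'–C2' gives the enol ether with O3 capped as its trimethylsilyl ether 3, and mild methanolysis then frees O3 while the primary tert-butyldimethylsilyl ether and the C3 and C4 stereocentres stay untouched.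

Step 3
Reactants: 4 (2R,3S)-2-(tert-butyldimethylsilyloxymethyl)-2,3-dihydrofuran-3-ol; 5 acetyl chloride
Product: 9 2-[(2R,5S)-5-(tert-butyldimethylsilyloxymethyl)-2,5-dihydrofuran-2-yl]acetic acid, via glycal acetate 6 (not isolated), via silyl ketene acetal 7 (not isolated), via trimethylsilyl ester 8 (not isolated)
Conditions: n-BuLi (1.0 equiv), THF, −78 °C; AcCl (1.0 equiv), −78 °C; cold solution added to LiN(iPr)2 (1.5 equiv)/Me3SiCl–Et3N, THF, −100 → −78 °C; warm to 25 °C; H2O, extraction at pH 4–5
Reagents that add atoms: none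
Why: O-Acetylation of the lithium alkoxide of 4 at −78 °C gives the labile allylic acetate 6, which is never isolated but enolised at once by LiN(iPr)2 with Me3SiCl present, so that the enolate is trapped on oxygen as the allyl silyl ketene acetal 7 before the ester can ionise and aromatise to a furan. On warming, 7 undergoes a concerted suprafacial [3,3]-sigmatropic shift over the six atoms CH2=C(OSiMe3)–O–C3–C2=C1 of the glycal, which forms the bond from the acetate carbon to the anomeric carbon, breaks the C3–O bond and moves the ring alkene to C3–C4 of the new 2,5-dihydrofuran, and water then cleaves silyl ester 8 to acid 9. The closest known reaction type is the Ireland–Claisen (ester enolate Claisen) rearrangement of furanoid glycal esters. No ring is closed: the five-membered ring of the sugar is carried through and the new bond is exocyclic. The one new stereocentre, C2, is controlled by the C3 stereocentre of the glycal, because the ketene acetal is tethered to the ring face that bears the C3 oxygen and can reach the anomeric carbon only on that face, trans to the C4 substituent, while C4 itself is untouched and becomes C5 (2R,5S). The selectivity needed is this complete 1,3-transfer of chirality across the ring together with O- over C-silylation, the first secured by the cyclic transition state and the second by trapping the enolate as it forms at low temperature.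

Step 4
Reactants: 9 2-[(2R,5S)-5-(tert-butyldimethylsilyloxymethyl)-2,5-dihydrofuran-2-yl]acetic acid
Product: 10 2-[(2R,5S)-5-(tert-butyldimethylsilyloxymethyl)-2,5-dihydrofuran-2-yl]ethan-1-ol
Conditions: LiAlH4, Et2O, 0 °C → rt
Reagents that add atoms: none
Why: Hydride reduction of the carboxylic acid with LiAlH4 should give the primary alcohol, and neither the silyl ether, the isolated ring alkene nor the two stereocentres are affected.

Step 5
Reactants: 10 2-[(2R,5S)-5-(tert-butyldimethylsilyloxymethyl)-2,5-dihydrofuran-2-yl]ethan-1-ol; 11 methyl (triphenylphosphoranylidene)acetate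
Product: 13 methyl (2E)-4-[(2R,5S)-5-(tert-butyldimethylsilyloxymethyl)-2,5-dihydrofuran-2-yl]but-2-enoate, via dihydrofuranylacetaldehyde 12 (not isolated)
Conditions: Dess–Martin periodinane (1.3 equiv), 11 (2.5 equiv), CH2Cl2, 0 °C → rt
Reagents that add atoms: none
Why: Tandem Dess–Martin oxidation and Wittig olefination: the stabilised ylide is present while the alcohol is oxidised, so the β-alkoxy aldehyde 12 is olefinated as it forms and has little time to lose the ring oxygen by β-elimination.

Step 6
Reactants: 13 methyl (2E)-4-[(2R,5S)-5-(tert-butyldimethylsilyloxymethyl)-2,5-dihydrofuran-2-yl]but-2-enoate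
Product: 14 methyl 4-[(2R,5S)-5-(tert-butyldimethylsilyloxymethyl)oxolan-2-yl]butanoate
Conditions: H2 (1 atm), 5% Rh/Al2O3, EtOAc, rt
Reagents that add atoms: none
Why: Heterogeneous catalytic hydrogenation should saturate the enoate and the ring alkene in one operation, rhodium on alumina being chosen because it causes little alkene migration or allylic C–O hydrogenolysis, so that C2 and C5 keep their configuration.

Step 7
Reactants: 14 methyl 4-[(2R,5S)-5-(tert-butyldimethylsilyloxymethyl)oxolan-2-yl]butanoate
Product: 15 methyl 4-[(2R,5S)-5-(hydroxymethyl)oxolan-2-yl]butanoate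
Conditions: camphorsulfonic acid (cat.), MeOH, 0 °C → rt
Reagents that add atoms: none
Why: Acid-catalysed methanolysis should remove the primary silyl ether, while the methyl ester is unchanged in methanol and the oxolane is inert.

Step 8
Reactants: 15 methyl 4-[(2R,5S)-5-(hydroxymethyl)oxolan-2-yl]butanoate
Product: 16 methyl 4-[(2R,5S)-5-formyloxolan-2-yl]butanoate
Conditions: Dess–Martin periodinane, CH2Cl2, 0 °C → rt; used crude
Reagents that add atoms: none
Why: Dess–Martin oxidation under non-basic conditions should give the α-alkoxy aldehyde without epimerising C5, and the crude aldehyde is taken on at once.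

Step 9
Reactants: 16 methyl 4-[(2R,5S)-5-formyloxolan-2-yl]butanoate
Product: 17 methyl 4-[(2R,5S)-5-ethynyloxolan-2-yl]butanoate
Conditions: dimethyl (1-diazo-2-oxopropyl)phosphonate, K2CO3, MeOH, 0 °C → rt
Reagents that add atoms: dimethyl (1-diazo-2-oxopropyl)phosphonate, COP(=O)(OC)C(=[N+]=[N-])C(C)=O
Why: Seyferth–Gilbert homologation in its Ohira–Bestmann form: methanolysis of the acyl group releases the diazomethylphosphonate anion, which adds to the aldehyde, and loss of dimethyl phosphate and N2 followed by a 1,2-hydrogen shift gives the terminal alkyne under a carbonate base that should neither epimerise C5 nor alter the methyl ester.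

Step 10
Reactants: 18 hept-6-yn-1-ol
Product: 20 (6E)-7-iodohept-6-en-1-ol, via alkenylzirconocene chloride 19 (not isolated)
Conditions: Cp2Zr(H)Cl (2.2 equiv), THF, rt; then I2, 0 °C
Reagents that add atoms: iodine, II
Why: Hydrozirconation–iodination: after the first equivalent of Cp2Zr(H)Cl is consumed by the hydroxyl group, syn addition of Zr–H across the terminal alkyne places zirconium on the end carbon, and iodinolysis with retention should give only the (E)-iodoalkene.

Step 11
Reactants: 20 (6E)-7-iodohept-6-en-1-ol
Product: 21 (6E)-7-iodohept-6-enal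
Conditions: Dess–Martin periodinane, CH2Cl2, 0 °C → rt
Reagents that add atoms: none
Why: Dess–Martin oxidation of a primary alcohol should stop at the aldehyde and leave the alkenyl iodide untouched.

Step 12
Reactants: 21 (6E)-7-iodohept-6-enal; 22 (triphenylphosphoranylidene)acetaldehyde
Product: 23 (2E,8E)-9-iodonona-2,8-dienal
Conditions: toluene, 80 °C
Reagents that add atoms: none
Why: Wittig olefination with a stabilised formyl ylide should give the (E)-enal, the saturated aldehyde reacting faster than the conjugated product so that a second homologation stays minor.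

Step 13
Reactants: 17 methyl 4-[(2R,5S)-5-ethynyloxolan-2-yl]butanoate; 23 (2E,8E)-9-iodonona-2,8-dienal
Product: 24 methyl 4-[(2R,5S)-5-[(3E,9E)-11-oxoundeca-3,9-dien-1-yn-1-yl]oxolan-2-yl]butanoate
Conditions: Pd(PPh3)2Cl2 (cat.), CuI (cat.), Et3N, THF, rt, degassed
Reagents that add atoms: none
Why: Sonogashira coupling: oxidative addition of the alkenyl iodide, transmetalation from the copper acetylide and reductive elimination should join the sp and sp2 carbons with retention of the (E)-geometry under amine conditions that the ester, oxolane and enal tolerate.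

Step 14
Reactants: 24 methyl 4-[(2R,5S)-5-[(3E,9E)-11-oxoundeca-3,9-dien-1-yn-1-yl]oxolan-2-yl]butanoate
Product: 25 methyl 4-[(2R,5S)-5-[(3E,9E)-12,12-dibromododeca-3,9,11-trien-1-yn-1-yl]oxolan-2-yl]butanoate
Conditions: CBr4, PPh3, CH2Cl2, 0 °C
Reagents that add atoms: carbon tetrabromide, BrC(Br)(Br)Br
Why: Corey–Fuchs-type dibromomethylenation: the ylide Ph3P=CBr2 formed from CBr4 and PPh3 olefinates the aldehyde in a Wittig reaction, which creates no stereochemical element.

Step 15
Reactants: 25 methyl 4-[(2R,5S)-5-[(3E,9E)-12,12-dibromododeca-3,9,11-trien-1-yn-1-yl]oxolan-2-yl]butanoate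
Product: 26 methyl 4-[(2R,5S)-5-[(3E,9E,11Z)-12-bromododeca-3,9,11-trien-1-yn-1-yl]oxolan-2-yl]butanoate
Conditions: Bu3SnH (1.05 equiv), Pd(PPh3)4 (cat.), toluene, rt
Reagents that add atoms: none
Why: Palladium-catalysed hydrogenolysis of a 1,1-dibromoalkene with a tin hydride: zerovalent palladium inserts selectively into the less hindered C–Br bond trans to the dienyl chain, and hydride transfer from tin followed by reductive elimination with retention leaves the bromine cis to the chain, giving the (11Z)-bromide, which should react far more slowly than the dibromide.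

**Compound list**

1 | thymidine | CC1=CN(C(=O)NC1=O)[C@H]2C[C@@H]([C@H](O2)CO)O | starting material
2 | 5'-O-(tert-butyldimethylsilyl)thymidine; 1-[(2R,4S,5R)-5-(tert-butyldimethylsilyloxymethyl)-4-hydroxyoxolan-2-yl]-5-methylpyrimidine-2,4-dione | CC1=CN(C(=O)NC1=O)[C@H]2C[C@@H]([C@H](O2)CO[Si](C)(C)C(C)(C)C)O | intermediate
3 | (2R,3S)-2-(tert-butyldimethylsilyloxymethyl)-3-(trimethylsilyloxy)-2,3-dihydrofuran | C[Si](C)(C)O[C@H]1C=CO[C@@H]1CO[Si](C)(C)C(C)(C)C | intermediate
4 | (2R,3S)-2-(tert-butyldimethylsilyloxymethyl)-2,3-dihydrofuran-3-ol (5-O-silyl-1,4-anhydro-2-deoxy-D-erythro-pent-1-enitol) | O[C@H]1C=CO[C@@H]1CO[Si](C)(C)C(C)(C)C | intermediate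
5 | acetyl chloride | CC(Cl)=O | starting material
6 | (2R,3S)-2-(tert-butyldimethylsilyloxymethyl)-2,3-dihydrofuran-3-yl acetate (3-O-acetyl-5-O-silyl glycal; OAc and CH2OSi trans) | CC(=O)O[C@H]1C=CO[C@@H]1CO[Si](C)(C)C(C)(C)C | intermediate
7 | (2R,3S)-2-(tert-butyldimethylsilyloxymethyl)-3-{[1-(trimethylsilyloxy)ethenyl]oxy}-2,3-dihydrofuran | C=C(O[Si](C)(C)C)O[C@H]1C=CO[C@@H]1CO[Si](C)(C)C(C)(C)C | intermediate
8 | trimethylsilyl 2-[(2R,5S)-5-(tert-butyldimethylsilyloxymethyl)-2,5-dihydrofuran-2-yl]acetate | C[Si](C)(C)OC(=O)C[C@@H]1C=C[C@@H](CO[Si](C)(C)C(C)(C)C)O1 | intermediate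
9 | 2-[(2R,5S)-5-(tert-butyldimethylsilyloxymethyl)-2,5-dihydrofuran-2-yl]acetic acid (2,5-trans) | OC(=O)C[C@@H]1C=C[C@@H](CO[Si](C)(C)C(C)(C)C)O1 | intermediate
10 | 2-[(2R,5S)-5-(tert-butyldimethylsilyloxymethyl)-2,5-dihydrofuran-2-yl]ethan-1-ol | OCC[C@@H]1C=C[C@@H](CO[Si](C)(C)C(C)(C)C)O1 | intermediate
11 | methyl (triphenylphosphoranylidene)acetate | COC(=O)C=P(c1ccccc1)(c1ccccc1)c1ccccc1 | starting material
12 | 2-[(2R,5S)-5-(tert-butyldimethylsilyloxymethyl)-2,5-dihydrofuran-2-yl]acetaldehyde | O=CC[C@@H]1C=C[C@@H](CO[Si](C)(C)C(C)(C)C)O1 | intermediate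
13 | methyl (2E)-4-[(2R,5S)-5-(tert-butyldimethylsilyloxymethyl)-2,5-dihydrofuran-2-yl]but-2-enoate | COC(=O)/C=C/C[C@@H]1C=C[C@@H](CO[Si](C)(C)C(C)(C)C)O1 | intermediate
14 | methyl 4-[(2R,5S)-5-(tert-butyldimethylsilyloxymethyl)oxolan-2-yl]butanoate | COC(=O)CCC[C@@H]1CC[C@@H](CO[Si](C)(C)C(C)(C)C)O1 | intermediate
15 | methyl 4-[(2R,5S)-5-(hydroxymethyl)oxolan-2-yl]butanoate | COC(=O)CCC[C@@H]1CC[C@@H](CO)O1 | intermediate
16 | methyl 4-[(2R,5S)-5-formyloxolan-2-yl]butanoate | COC(=O)CCC[C@@H]1CC[C@@H](C=O)O1 | intermediate
17 | methyl 4-[(2R,5S)-5-ethynyloxolan-2-yl]butanoate | COC(=O)CCC[C@@H]1CC[C@@H](C#C)O1 | intermediate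
18 | hept-6-yn-1-ol | C#CCCCCCO | starting material
19 | chlorobis(cyclopentadienyl)zirconium (E)-alkenyl species from 18, with the oxygen also bound to a chlorozirconocene unit | Cl[Zr](OCCCCC/C=C/[Zr](Cl)(C1C=CC=C1)C1C=CC=C1)(C1C=CC=C1)C1C=CC=C1 | intermediate
20 | (6E)-7-iodohept-6-en-1-ol | OCCCCC/C=C/I | intermediate
21 | (6E)-7-iodohept-6-enal | O=CCCCC/C=C/I | intermediate
22 | (triphenylphosphoranylidene)acetaldehyde | O=CC=P(c1ccccc1)(c1ccccc1)c1ccccc1 | starting material
23 | (2E,8E)-9-iodonona-2,8-dienal | O=C/C=C/CCCC/C=C/I | intermediate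
24 | methyl 4-[(2R,5S)-5-[(3E,9E)-11-oxoundeca-3,9-dien-1-yn-1-yl]oxolan-2-yl]butanoate | COC(=O)CCC[C@@H]1CC[C@@H](C#C/C=C/CCCC/C=C/C=O)O1 | intermediate
25 | methyl 4-[(2R,5S)-5-[(3E,9E)-12,12-dibromododeca-3,9,11-trien-1-yn-1-yl]oxolan-2-yl]butanoate | COC(=O)CCC[C@@H]1CC[C@@H](C#C/C=C/CCCC/C=C/C=C(Br)Br)O1 | intermediate
26 | methyl 4-[(2R,5S)-5-[(3E,9E,11Z)-12-bromododeca-3,9,11-trien-1-yn-1-yl]oxolan-2-yl]butanoate | COC(=O)CCC[C@@H]1CC[C@@H](C#C/C=C/CCCC/C=C/C=C\Br)O1 | target

**Step count and risk**

Total: 15 steps. Longest linear sequence: 12 steps (steps 1–9, then 13–15); the side-chain branch (steps 10–12) joins at step 13.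

Steps most likely to fail:

1. Step 3 (key step). The allylic glycal ester may ionise and aromatise to a furan before it is enolised, and part of the enolate may be silylated on carbon, which cannot rearrange. The fallback sets out from 4 and comes back at 10. It dispenses with the ester and the strong base by using an Eschenmoser amide-acetal Claisen rearrangement. Compound 4 is heated with N,N-dimethylacetamide dimethyl acetal in toluene with removal of methanol. Through the ketene N,O-acetal and the same suprafacial shift this should give 2-[(2R,5S)-5-(tert-butyldimethylsilyloxymethyl)-2,5-dihydrofuran-2-yl]-N,N-dimethylacetamide F1. Reduction of the tertiary amide with LiEt3BH in THF at 0 °C should then give alcohol 10.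

2. Step 5. Ring opening of aldehyde 12 by β-elimination of the ring oxygen, and reclosure with loss of the trans relationship, may outrun olefination. The fallback sets out from 10 and comes back at 14. It avoids the carbonyl intermediate by building the chain through alkylation. Compound 10 is converted with I2, PPh3 and imidazole into (2R,5S)-2-(2-iodoethyl)-5-(tert-butyldimethylsilyloxymethyl)-2,5-dihydrofuran F2. This alkylates sodium dimethyl malonate (NaH, THF–DMF) to give dimethyl 2-{2-[(2R,5S)-5-(tert-butyldimethylsilyloxymethyl)-2,5-dihydrofuran-2-yl]ethyl}propanedioate F3. Krapcho dealkoxycarbonylation (LiCl, wet DMSO, 140 °C) should give methyl 4-[(2R,5S)-5-(tert-butyldimethylsilyloxymethyl)-2,5-dihydrofuran-2-yl]butanoate F4, and hydrogenation under the conditions of step 6 gives 14.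

3. Step 15. The tin hydride may hydrostannate the enyne under palladium catalysis, the monobromide may be reduced further, or selection between the two C–Br bonds may be incomplete. The fallback sets out from 24 and comes back at 26, skipping step 14. It is a metal-free (Z)-selective Wittig bromomethylenation: aldehyde 24 is treated in THF at −78 °C with the ylide made from (bromomethyl)triphenylphosphonium bromide and KOtBu. This should give 26 directly with the (11Z)-bromide predominating. No new compound is made on this path (F0).

**Further compounds**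

F1 | step 3 | 2-[(2R,5S)-5-(tert-butyldimethylsilyloxymethyl)-2,5-dihydrofuran-2-yl]-N,N-dimethylacetamide | CN(C)C(=O)C[C@@H]1C=C[C@@H](CO[Si](C)(C)C(C)(C)C)O1
F2 | step 5 | (2R,5S)-2-(2-iodoethyl)-5-(tert-butyldimethylsilyloxymethyl)-2,5-dihydrofuran | ICC[C@@H]1C=C[C@@H](CO[Si](C)(C)C(C)(C)C)O1
F3 | step 5 | dimethyl 2-{2-[(2R,5S)-5-(tert-butyldimethylsilyloxymethyl)-2,5-dihydrofuran-2-yl]ethyl}propanedioate | COC(=O)C(CC[C@@H]1C=C[C@@H](CO[Si](C)(C)C(C)(C)C)O1)C(=O)OC
F4 | step 5 | methyl 4-[(2R,5S)-5-(tert-butyldimethylsilyloxymethyl)-2,5-dihydrofuran-2-yl]butanoate | COC(=O)CCC[C@@H]1C=C[C@@H](CO[Si](C)(C)C(C)(C)C)O1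
F0 | step 15 | none | none
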